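**Retrosynthetic overview**
1. The strategy rests on the C1–C2 bond. C1 is a quaternary bridgehead held between the gem-dimethyl carbon C8 and the bridging ketone C9, so its link to ring A is the most crowded bond of the bicyclo[3.3.1]nonane. It is therefore made last and intramolecularly, by π-acid catalysis.
2. Endgame: the catechol and the C2/C4 enol are freed from silyl ethers and a methyl enol ether. The C3–aroyl bond comes from C3 lithiation of a 2-methoxyenone, and C2–OMe comes from C2–Br.
3. Key disconnection C1–C2: ring A (C1-C2-C3-C4-C5-C9) opens to a ring B silyl enol ether (C9–OSi, C1=C9) carrying an axial bromopropynoyl group (C4-C3-C2) on C5.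
4. Ring B (C1-C8-C7-C6-C5-C9) is cyclohexane-1,3-dione. C1 prenyl goes on first, then C7 by asymmetric allylation (the only external source of chirality). C8 follows by MeLi transposition and conjugate methylation, then C5 geranyl and C5 acyl (aldol, oxidation).
5. Ring order: B is purchased and A is closed in the key step. The stereochemical relay runs C7 → C5 → C1.

Key step: step 13

Labels: C1–C9 are the atoms of the bicyclic target and are used for all intermediates. They are C1 prenyl bridgehead, C2, C3 aroyl carbon, C4, C5 geranyl bridgehead, C6 CH2, C7 prenyl CH, C8 CMe2 and C9 bridging C=O. Prenyl = 3-methylbut-2-enyl; geranyl = (2E)-3,7-dimethylocta-2,6-dienyl.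
Assumption: the ligand of step 4 is taken as whichever enantiomer delivers the (R) allylation product; the sense is to be checked at that stage.

**Step 1**
Reactants: 1 cyclohexane-1,3-dione; 2 prenyl bromide
Product: 3 2-prenylcyclohexane-1,3-dione
Conditions: KOH (1 equiv), H2O, 0 °C → rt
Reagents that add atoms: none
Why: C-alkylation (SN2) of the stabilised dione enolate by an allylic bromide is favoured in water, where hydrogen bonding masks the enolate oxygens, and it places the future C1 prenyl group.

**Step 2**
Reactants: 3 2-prenylcyclohexane-1,3-dione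
Product: 4 3-methoxy-2-prenylcyclohex-2-en-1-one
Conditions: Me2SO4, K2CO3, acetone, reflux
Reagents that add atoms: dimethyl sulfate, COS(=O)(=O)OC
Why: O-methylation of the enolate by a hard electrophile gives the vinylogous ester needed for a Stork–Danheiser sequence, and the basic medium avoids acid-catalysed addition of the enol to the prenyl double bond.

**Step 3**
Reactants: 4 3-methoxy-2-prenylcyclohex-2-en-1-one
Product: 5 allyl 5-methoxy-6-prenylcyclohexa-1,5-dien-1-yl carbonate
Conditions: LiN(i-Pr)2, TMEDA, THF, −78 °C; allyl chloroformate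
Reagents that add atoms: allyl chloroformate, C=CCOC(=O)Cl
Why: Kinetic deprotonation of a vinylogous ester occurs at the α′ methylene (future C7), and the lithium dienolate is O-acylated by the chloroformate (enol carbonate formation), with TMEDA favouring the oxygen terminus.

**Step 4**
Reactants: 5 allyl 5-methoxy-6-prenylcyclohexa-1,5-dien-1-yl carbonate
Product: 6 (6R)-6-allyl-3-methoxy-2-prenylcyclohex-2-en-1-one
Conditions: Pd2(dba)3·CHCl3 (2.5 mol %), ANDEN-phenyl Trost ligand (5.5 mol %, enantiomer matched to the required C7 configuration), 1,4-dioxane, 23 °C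
Reagents that add atoms: none
Why: In this decarboxylative asymmetric allylic alkylation (Tsuji–Trost type) zerovalent palladium ionises the allyl carbonate, CO2 is lost and the enolate is allylated regiospecifically at C7 inside the chiral pocket of the ligand, which selects the enolate face and sets C7, while the neutral medium keeps the α-tertiary centre from racemising.

**Step 5**
Reactants: 6 (6R)-6-allyl-3-methoxy-2-prenylcyclohex-2-en-1-one
Product: 7 (6R)-3-methoxy-2,6-diprenylcyclohex-2-en-1-one
Conditions: second-generation Grubbs catalyst (H2IMes)(PCy3)Cl2Ru=CHPh (3 mol %), 2-methyl-2-butene (solvent), 40 °C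
Reagents that add atoms: 2-methyl-2-butene, CC=C(C)C
Why: Olefin cross-metathesis turns the terminal allyl group into prenyl, while the prenyl group already present can only exchange degenerately and the tetrasubstituted ring alkene is inert.

**Step 6**
Reactants: 7 (6R)-3-methoxy-2,6-diprenylcyclohex-2-en-1-one
Product: 9 (4R)-3-methyl-2,4-diprenylcyclohex-2-en-1-one, via tertiary allylic alcohol 8 (not isolated)
Conditions: MeLi, Et2O, −78 → 0 °C; then 1 M HCl, THF, 0 °C
Reagents that add atoms: methyllithium, [Li]C
Why: In this Stork–Danheiser transposition MeLi adds 1,2 to the vinylogous ester carbonyl (future C8) and acid hydrolysis of the enol ether with loss of methanol moves the carbonyl to C9, leaving C7 (now γ to the enone) untouched under the brief mild acid treatment.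

**Step 7**
Reactants: 9 (4R)-3-methyl-2,4-diprenylcyclohex-2-en-1-one
Product: 11 (2S,4R)-3,3-dimethyl-2,4-diprenylcyclohexan-1-one (prenyl groups cis), via trimethylsilyl enol ether 10 (not isolated)
Conditions: MeMgBr, CuBr·SMe2 (15 mol %), Me3SiCl, HMPA, THF, −78 → −20 °C; then 1 M HCl, THF, 0 °C, short
Reagents that add atoms: methylmagnesium bromide, C[Mg]Br; chlorotrimethylsilane, C[Si](C)(C)Cl (silicon stays only in 10)
Why: Copper-catalysed conjugate addition of the Grignard reagent, accelerated by Me3SiCl for a fully substituted enone, completes the C8 gem-dimethyl group, and short hydrolysis of 10 protonates C1 along the axial trajectory anti to the axial C8 methyl, so the C1 prenyl group ends equatorial and cis to the C7 prenyl group, as step 9 requires.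

**Step 8**
Reactants: 11 (2S,4R)-3,3-dimethyl-2,4-diprenylcyclohexan-1-one; 12 geranyl bromide
Product: 13 (2S,4S,6RS)-6-geranyl-3,3-dimethyl-2,4-diprenylcyclohexan-1-one (C5 epimers)
Conditions: LiN(i-Pr)2, THF, −78 °C; 12, DMPU, −78 → 0 °C
Reagents that add atoms: none
Why: In this kinetic enolate alkylation the amide base takes a proton from the open C5 methylene rather than the C1 methine next to C8, and the C5 configuration is irrelevant because the centre is enolised again in step 9.

**Step 9**
Reactants: 13 6-geranyl-3,3-dimethyl-2,4-diprenylcyclohexan-1-one; 14 3-(trimethylsilyl)prop-2-ynal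
Product: 15 (2R,4S,6S)-2-geranyl-2-[1-hydroxy-3-(trimethylsilyl)prop-2-ynyl]-5,5-dimethyl-4,6-diprenylcyclohexan-1-one (carbinol epimers; C4 trans to the C7 prenyl)
Conditions: LiN(i-Pr)2, THF, −78 → 0 °C; 14, −78 °C; AcOH quench at −78 °C
Reagents that add atoms: none
Why: This is an aldol addition of the tetrasubstituted lithium enolate (C5–H is far more accessible than the neopentyl-type C1–H), in which, with both prenyl groups equatorial, the aldehyde approaches C5 axially on the face carrying only the axial hydrogens of C7 and C1, so C4 enters trans to the C7 prenyl and geranyl becomes equatorial, which sets C5.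

**Step 10**
Reactants: 15 aldol adduct
Product: 16 (2S,4S,6S)-2-geranyl-5,5-dimethyl-4,6-diprenyl-2-[3-(trimethylsilyl)prop-2-ynoyl]cyclohexan-1-one
Conditions: Dess–Martin periodinane, CH2Cl2, 0 °C → rt
Reagents that add atoms: none
Why: Dess–Martin oxidation converts the hindered propargylic alcohol into the ynone under nearly neutral conditions that spare the alkenes, the alkynylsilane and the non-enolisable 1,3-diketone.

**Step 11**
Reactants: 16 silyl ynone
Product: 17 (2S,4S,6S)-2-(3-bromoprop-2-ynoyl)-2-geranyl-5,5-dimethyl-4,6-diprenylcyclohexan-1-one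
Conditions: NBS (1.05 equiv), AgNO3 (10 mol %), dry acetone, 0 °C → rt, dark
Reagents that add atoms: N-bromosuccinimide, O=C1CCC(=O)N1Br
Why: In this silver-catalysed bromodesilylation monovalent silver turns the alkynylsilane into a silver acetylide that takes bromine from NBS much faster than the trisubstituted alkenes do, and it is run before the enol ether exists because that group would be brominated.

**Step 12**
Reactants: 17 bromoynone
Product: 18 3-bromo-1-[(1S,5S)-2-(tert-butyldimethylsilyloxy)-1-geranyl-4,4-dimethyl-3,5-diprenylcyclohex-2-en-1-yl]prop-2-yn-1-one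
Conditions: t-BuMe2SiOTf, i-Pr2NEt, CH2Cl2, 0 °C → rt
Reagents that add atoms: tert-butyldimethylsilyl triflate, CC(C)(C)[Si](C)(C)OS(=O)(=O)C(F)(F)F
Why: In this soft enolisation the C9 oxygen is silylated and C1–H, the only α-hydrogen in the molecule, is lost to a non-nucleophilic amine, which gives a single enol ether regioisomer, erases the C1 centre and never exposes the bromoynone to strong base.

**Step 13**
Reactants: 18 silyl enol ether bromoynone
Product: 19 (1R,5R,7S)-2-bromo-5-geranyl-8,8-dimethyl-1,7-diprenylbicyclo[3.3.1]non-2-ene-4,9-dione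
Conditions: (t-Bu)3PAuNTf2 (5 mol %), acetone, H2O (2 equiv), 23 °C
Reagents that add atoms: none
Why: π-Coordination of the cationic monovalent gold fragment (t-Bu)3PAu+ to the C2≡C3 triple bond makes C2 electrophilic, C1 of the enol silane attacks it on the side away from the metal, water strips the silyl group from the resulting C9 oxocarbenium ion, and protonolysis of the C3–Au bond releases the 2-bromoenone and the catalyst. The closest known reaction type is the gold-catalysed carbocyclisation of cyclic silyl enol ethers onto tethered alkynes, 1-bromoalkynes included, which delivers bicyclo[3.3.1]nonenones. Ring A (C1-C2-C3-C4-C5-C9) closes in the 6-endo-dig mode, with both alkyne carbons ending inside the new ring. The one new stereocentre, C1, is dictated by C5, because the axial acyl tether can reach only one face of the C1=C9 double bond, so C2 is delivered cis to C4 and the C1 prenyl group is pushed into the equatorial position of ring B. The step needs 6-endo rather than 5-exo attack (the ynone polarisation puts the positive charge on C2, the 5-exo product would be a strained bicyclo[2.2.1]heptanone, and the bulky phosphine disfavours the tighter exo transition state), C- rather than O-attack (the oxygen is capped by silicon), and attack by the enol ether rather than by the geranyl C2'=C3' alkene, which forms a 1,6-enyne with the alkyne but is a much weaker nucleophile towards an electron-poor alkyne and is not held over it. The vinylgold pathway also avoids the strained six-membered cyclic allenolate that a purely anionic 6-endo Michael closure would have to pass through.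

**Step 14**
Reactants: 19 bicyclic bromoenone
Product: 20 (1S,5R,7S)-5-geranyl-2-methoxy-8,8-dimethyl-1,7-diprenylbicyclo[3.3.1]non-2-ene-4,9-dione
Conditions: NaOMe, MeOH, 0 °C → rt
Reagents that add atoms: sodium methoxide, [Na+].[O-]C
Why: Addition–elimination (vinylogous acyl substitution) of methoxide at C2 of the β-bromoenone is fast at low temperature, which limits retro-Claisen attack on the C4/C9 diketone, and it brings C2 to the oxidation level of the trione.

**Step 15**
Reactants: 21 3,4-dihydroxybenzoic acid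
Product: 22 tert-butyldimethylsilyl 3,4-bis(tert-butyldimethylsilyloxy)benzoate
Conditions: t-BuMe2SiCl (3.3 equiv), imidazole, DMF, rt
Reagents that add atoms: tert-butyldimethylsilyl chloride, CC(C)(C)[Si](C)(C)Cl
Why: Exhaustive imidazole-promoted silylation masks both phenols and turns the acid into its silyl ester.

**Step 16**
Reactants: 22 tris-silyl derivative
Product: 23 3,4-bis(tert-butyldimethylsilyloxy)benzoyl chloride
Conditions: (COCl)2, DMF (cat.), CH2Cl2, 0 °C → rt
Reagents that add atoms: oxalyl chloride, O=C(Cl)C(=O)Cl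
Why: The silyl ester reacts with the Vilsmeier-type chloroiminium salt to give the acid chloride under neutral conditions, without the HCl that would cleave the aryl silyl ethers.

**Step 17**
Reactants: 20 2-methoxyenone; 23 acid chloride
Product: 24 (1S,5S,7S)-3-[3,4-bis(tert-butyldimethylsilyloxy)benzoyl]-5-geranyl-2-methoxy-8,8-dimethyl-1,7-diprenylbicyclo[3.3.1]non-2-ene-4,9-dione
Conditions: lithium 2,2,6,6-tetramethylpiperidide (from the amine and n-BuLi), THF, −78 °C; 23, −78 °C → −40 °C
Reagents that add atoms: none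
Why: With both bridgeheads quaternary, the hindered lithium amide removes the vinylic C3–H between the methoxy-bearing C2 and the C4 carbonyl (α-lithiation of a vinylogous ester), and the vinyllithium is acylated by 23.

**Step 18**
Reactants: 24 aroylated methyl enol ether
Product: 25 (1R,5R,7S)-3-[3,4-bis(tert-butyldimethylsilyloxy)benzoyl]-5-geranyl-4-hydroxy-8,8-dimethyl-1,7-diprenylbicyclo[3.3.1]non-3-ene-2,9-dione
Conditions: LiCl, DMSO, 120 °C, argon; dilute HCl work-up
Reagents that add atoms: none
Why: Nucleophilic demethylation (Krapcho-type SN2 at methyl by chloride) releases the stabilised β-triketone enolate, and any aryl silyl ether lost here is of no consequence because step 19 removes both.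

**Step 19**
Reactants: 25 bis-silyl ether
Product: 26 target, (1R,5R,7S)-3-(3,4-dihydroxybenzoyl)-5-geranyl-4-hydroxy-8,8-dimethyl-1,7-diprenylbicyclo[3.3.1]non-3-ene-2,9-dione
Conditions: Bu4NF, AcOH (1:1), THF, 0 °C
Reagents that add atoms: none
Why: Fluoride desilylation buffered with acetic acid frees the catechol without exposing it or the enolised triketone to base, or to acid that could cyclise the enol onto a prenyl group.

**Compound list**
1 | cyclohexane-1,3-dione | O=C1CCCC(=O)C1 | starting material
2 | prenyl bromide (1-bromo-3-methylbut-2-ene) | CC(C)=CCBr | starting material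
3 | 2-prenylcyclohexane-1,3-dione | CC(C)=CCC1C(=O)CCCC1=O | intermediate
4 | 3-methoxy-2-prenylcyclohex-2-en-1-one | COC1=C(CC=C(C)C)C(=O)CCC1 | intermediate
5 | allyl 5-methoxy-6-prenylcyclohexa-1,5-dien-1-yl carbonate | COC1=C(CC=C(C)C)C(OC(=O)OCC=C)=CCC1 | intermediate
6 | (6R)-6-allyl-3-methoxy-2-prenylcyclohex-2-en-1-one | COC1=C(CC=C(C)C)C(=O)[C@@H](CC=C)CC1 | intermediate
7 | (6R)-3-methoxy-2,6-diprenylcyclohex-2-en-1-one | COC1=C(CC=C(C)C)C(=O)[C@@H](CC=C(C)C)CC1 | intermediate
8 | (6R)-3-methoxy-1-methyl-2,6-diprenylcyclohex-2-en-1-ol (carbinol epimers, not isolated) | COC1=C(CC=C(C)C)C(C)(O)[C@@H](CC=C(C)C)CC1 | intermediate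
9 | (4R)-3-methyl-2,4-diprenylcyclohex-2-en-1-one | O=C1C(CC=C(C)C)=C(C)[C@@H](CC=C(C)C)CC1 | intermediate
10 | [(4R)-3,3-dimethyl-2,4-diprenylcyclohex-1-en-1-yl]oxytrimethylsilane (not isolated) | C[Si](C)(C)OC1=C(CC=C(C)C)C(C)(C)[C@@H](CC=C(C)C)CC1 | intermediate
11 | (2S,4R)-3,3-dimethyl-2,4-diprenylcyclohexan-1-one | O=C1[C@@H](CC=C(C)C)C(C)(C)[C@@H](CC=C(C)C)CC1 | intermediate
12 | geranyl bromide | CC(C)=CCC/C(C)=C/CBr | starting material
13 | (2S,4S,6RS)-6-geranyl-3,3-dimethyl-2,4-diprenylcyclohexan-1-one | CC(C)=CCC/C(C)=C/CC1C[C@H](CC=C(C)C)C(C)(C)[C@H](CC=C(C)C)C1=O | intermediate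
14 | 3-(trimethylsilyl)prop-2-ynal | C[Si](C)(C)C#CC=O | starting material
15 | (2R,4S,6S)-2-geranyl-2-[1-hydroxy-3-(trimethylsilyl)prop-2-ynyl]-5,5-dimethyl-4,6-diprenylcyclohexan-1-one (carbinol epimers) | CC(C)=CCC/C(C)=C/C[C@]1(C(O)C#C[Si](C)(C)C)C[C@H](CC=C(C)C)C(C)(C)[C@H](CC=C(C)C)C1=O | intermediate
16 | (2S,4S,6S)-2-geranyl-5,5-dimethyl-4,6-diprenyl-2-[3-(trimethylsilyl)prop-2-ynoyl]cyclohexan-1-one | CC(C)=CCC/C(C)=C/C[C@]1(C(=O)C#C[Si](C)(C)C)C[C@H](CC=C(C)C)C(C)(C)[C@H](CC=C(C)C)C1=O | intermediate
17 | (2S,4S,6S)-2-(3-bromoprop-2-ynoyl)-2-geranyl-5,5-dimethyl-4,6-diprenylcyclohexan-1-one | CC(C)=CCC/C(C)=C/C[C@]1(C(=O)C#CBr)C[C@H](CC=C(C)C)C(C)(C)[C@H](CC=C(C)C)C1=O | intermediate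
18 | 3-bromo-1-[(1S,5S)-2-(tert-butyldimethylsilyloxy)-1-geranyl-4,4-dimethyl-3,5-diprenylcyclohex-2-en-1-yl]prop-2-yn-1-one | CC(C)=CCC/C(C)=C/C[C@]1(C(=O)C#CBr)C[C@H](CC=C(C)C)C(C)(C)C(CC=C(C)C)=C1O[Si](C)(C)C(C)(C)C | intermediate
19 | (1R,5R,7S)-2-bromo-5-geranyl-8,8-dimethyl-1,7-diprenylbicyclo[3.3.1]non-2-ene-4,9-dione | CC(C)=CCC/C(C)=C/C[C@@]12C[C@H](CC=C(C)C)C(C)(C)[C@@](CC=C(C)C)(C(Br)=CC1=O)C2=O | intermediate
20 | (1S,5R,7S)-5-geranyl-2-methoxy-8,8-dimethyl-1,7-diprenylbicyclo[3.3.1]non-2-ene-4,9-dione | CC(C)=CCC/C(C)=C/C[C@@]12C[C@H](CC=C(C)C)C(C)(C)[C@@](CC=C(C)C)(C(OC)=CC1=O)C2=O | intermediate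
21 | 3,4-dihydroxybenzoic acid | OC(=O)c1ccc(O)c(O)c1 | starting material
22 | tert-butyldimethylsilyl 3,4-bis(tert-butyldimethylsilyloxy)benzoate | CC(C)(C)[Si](C)(C)OC(=O)c1ccc(O[Si](C)(C)C(C)(C)C)c(O[Si](C)(C)C(C)(C)C)c1 | intermediate
23 | 3,4-bis(tert-butyldimethylsilyloxy)benzoyl chloride | O=C(Cl)c1ccc(O[Si](C)(C)C(C)(C)C)c(O[Si](C)(C)C(C)(C)C)c1 | intermediate
24 | (1S,5S,7S)-3-[3,4-bis(tert-butyldimethylsilyloxy)benzoyl]-5-geranyl-2-methoxy-8,8-dimethyl-1,7-diprenylbicyclo[3.3.1]non-2-ene-4,9-dione | CC(C)=CCC/C(C)=C/C[C@@]12C[C@H](CC=C(C)C)C(C)(C)[C@@](CC=C(C)C)(C(OC)=C(C(=O)c3ccc(O[Si](C)(C)C(C)(C)C)c(O[Si](C)(C)C(C)(C)C)c3)C1=O)C2=O | intermediate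
25 | (1R,5R,7S)-3-[3,4-bis(tert-butyldimethylsilyloxy)benzoyl]-5-geranyl-4-hydroxy-8,8-dimethyl-1,7-diprenylbicyclo[3.3.1]non-3-ene-2,9-dione | CC(C)=CCC/C(C)=C/C[C@@]12C[C@H](CC=C(C)C)C(C)(C)[C@@](CC=C(C)C)(C(=O)C(C(=O)c3ccc(O[Si](C)(C)C(C)(C)C)c(O[Si](C)(C)C(C)(C)C)c3)=C1O)C2=O | intermediate
26 | (1R,5R,7S)-3-(3,4-dihydroxybenzoyl)-5-geranyl-4-hydroxy-8,8-dimethyl-1,7-diprenylbicyclo[3.3.1]non-3-ene-2,9-dione | CC(C)=CCC/C(C)=C/C[C@@]12C[C@H](CC=C(C)C)C(C)(C)[C@@](CC=C(C)C)(C(=O)C(C(=O)c3ccc(O)c(O)c3)=C1O)C2=O | target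

**Total step count:** 19. **Longest linear sequence:** 17 (steps 1–14 and 17–19).

**Steps most likely to fail**

1. Step 13. Joining two fully substituted carbons next to C8 may be too slow. Protodesilylation of the enol ether, cycloisomerisation of the alkyne with the geranyl alkene, or a 1,2-shift of bromine on gold could then take over.
   - The fallback sets out from 13 and comes back at 20. It replaces the alkyne closure by a double acylation.
   - 13 is treated with Me3SiOTf and Et3N to give the trimethylsilyl enol ether F1.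
   - F1 reacts with malonyl dichloride (CH2Cl2, −10 °C) and then aqueous KOH with BnEt3NCl. This is an Effenberger-type cyclisation that acylates C5 and then C1, with both new bonds axial and trans to the C7 prenyl group. It gives the bicyclic trione F2.
   - O-methylation of F2 with Me3SiCHN2 gives 20, which is separated by chromatography from the 4-methoxy regioisomer F3.

2. Step 9. Enolisation of the hindered ketone may be incomplete or may stray to C1. Facial selectivity at C5 may be poor if any C1-axial epimer is present, and the aldol may reverse on warming.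
   - The fallback sets out from 9 and comes back at 15. It quaternises C5 while C1 is still sp2.
   - LiN(i-Pr)2 and 12 convert 9 into the 6-geranyl enone F4.
   - A second deprotonation at the only α′ site, addition of 14 and capping of the aldolate with Me3SiCl give the silylated aldol F5.
   - In this dienolate A1,2 strain with the C8 methyl holds the C7 prenyl group pseudoaxial, so it screens one face of C5 and C4 again enters trans to it.
   - Copper-catalysed conjugate methylation under the conditions of step 7 gives the bis-silyl compound F6. Mild acid hydrolysis of F6, with axial protonation at C1, returns 15.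

3. Step 12. Removal of the crowded C1–H may be sluggish, and the amine or the triflate may degrade the bromoynone before the enol ether forms.
   - The fallback sets out from 15 and comes back at 18. It enolises with strong base before any ynone exists and oxidises last.
   - 1-(Trimethylsilyl)imidazole converts 15 into the silyl ether F7.
   - KN(SiMe3)2 followed by t-BuMe2SiOTf gives the C9 tert-butyldimethylsilyl enol ether F8. C1–H is the only acidic hydrogen in F7, and retro-aldol is blocked.
   - K2CO3 in MeOH removes both trimethylsilyl groups to give the terminal alkynol F9.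
   - n-BuLi (2 equiv) and then CBr4 brominate the acetylide without electrophilic bromine, giving the bromoalkynol F10.
   - MnO2 oxidises F10 to 18.

**Further compounds**
F1 | step 13 | trimethylsilyl enol ether of 13 (C5=C9) | CC(C)=CCC/C(C)=C/CC1=C(O[Si](C)(C)C)[C@@H](CC=C(C)C)C(C)(C)[C@@H](CC=C(C)C)C1
F2 | step 13 | 5-geranyl-8,8-dimethyl-1,7-diprenylbicyclo[3.3.1]nonane-2,4,9-trione | CC(C)=CCC/C(C)=C/C[C@@]12C[C@H](CC=C(C)C)C(C)(C)[C@@](CC=C(C)C)(C(=O)CC1=O)C2=O
F3 | step 13 | 4-methoxy regioisomer of 20 (5-geranyl-4-methoxy-8,8-dimethyl-1,7-diprenylbicyclo[3.3.1]non-3-ene-2,9-dione) | CC(C)=CCC/C(C)=C/C[C@@]12C[C@H](CC=C(C)C)C(C)(C)[C@@](CC=C(C)C)(C(=O)C=C1OC)C2=O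
F4 | step 9 | 6-geranyl-3-methyl-2,4-diprenylcyclohex-2-en-1-one (C5 epimers) | CC(C)=CCC/C(C)=C/CC1C[C@H](CC=C(C)C)C(C)=C(CC=C(C)C)C1=O
F5 | step 9 | 6-geranyl-3-methyl-2,4-diprenyl-6-[3-(trimethylsilyl)-1-(trimethylsilyloxy)prop-2-ynyl]cyclohex-2-en-1-one | CC(C)=CCC/C(C)=C/C[C@]1(C(O[Si](C)(C)C)C#C[Si](C)(C)C)C[C@H](CC=C(C)C)C(C)=C(CC=C(C)C)C1=O
F6 | step 9 | C9 trimethylsilyl enol ether of the O-trimethylsilyl ether of 15 | CC(C)=CCC/C(C)=C/C[C@]1(C(O[Si](C)(C)C)C#C[Si](C)(C)C)C[C@H](CC=C(C)C)C(C)(C)C(CC=C(C)C)=C1O[Si](C)(C)C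
F7 | step 12 | O-trimethylsilyl ether of 15 | CC(C)=CCC/C(C)=C/C[C@]1(C(O[Si](C)(C)C)C#C[Si](C)(C)C)C[C@H](CC=C(C)C)C(C)(C)[C@H](CC=C(C)C)C1=O
F8 | step 12 | C9 tert-butyldimethylsilyl enol ether of F7 | CC(C)=CCC/C(C)=C/C[C@]1(C(O[Si](C)(C)C)C#C[Si](C)(C)C)C[C@H](CC=C(C)C)C(C)(C)C(CC=C(C)C)=C1O[Si](C)(C)C(C)(C)C
F9 | step 12 | terminal alkynol with C9 tert-butyldimethylsilyl enol ether | CC(C)=CCC/C(C)=C/C[C@]1(C(O)C#C)C[C@H](CC=C(C)C)C(C)(C)C(CC=C(C)C)=C1O[Si](C)(C)C(C)(C)C
F10 | step 12 | bromoalkynol with C9 tert-butyldimethylsilyl enol ether | CC(C)=CCC/C(C)=C/C[C@]1(C(O)C#CBr)C[C@H](CC=C(C)C)C(C)(C)C(CC=C(C)C)=C1O[Si](C)(C)C(C)(C)C
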